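Leave a flask for 20 min and the question becomes how far the reagent has carried the substrate.

in all of them: reagent 0.475 mM
- north-east: substrate 3.4 × 10⁻⁴ M; run made earlier
- north: substrate 7.5 × 10⁻⁴ M; run made earlier
- flask: substrate 5.0 × 10⁻⁴ M; time 20 min

- north-east (time / min: substrate / %, single product / %): 0.833: 60.3, 23.9; 2.50: 42.9, 29.8; 5.00: 37.8, 23.0; 6.00: 38.4, 18.6; 10.0: 33.7, 11.4; 12.0: 33.7, 10.7; 15.0: 31.8, 8.2
- north (time / min: substrate / %, single product / %): 0.833: 67.0, 21.7; 2.50: 59.4, 24.5; 5.00: 58.7, 15.5; 6.00: 58.6, 13.1; 10.0: 62.0, 8.4; 12.0: 60.2, 4.9; 15.0: 62.2, 2.0

(standard deviation of a reading: 1 percentage point)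

- what was read earlier has a scatter of 1 percentage point, one standard deviation

- substrate at 20 min, in percent of the substrate charged
- single product at 20 min, in percent of the substrate charged
- other mono adduct at 20 min, in percent of the substrate charged
- bis adduct at 20 min, in percent of the substrate charged

In the flask the reagent is charged in the smaller amount, which makes it the limiting reagent, so you write its balance in fractions of the substrate charged. A mono adduct holds one reagent and the bis adduct holds two.

Now read the tables from the bottom. The north run charges a ratio of 0.633 reagent to substrate. Its substrate reads 59.4% at 2.50 min and 62.2% at 15.0 min, so it has stopped falling, while its single product goes on dropping to 2.0%. Counting the whole charge as taken up, that run gives an uptake of 1.68, the reagent taken up per substrate gone.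

The north-east run has a ratio of 1.40, and the same count gives 2.05, more than two. Some of its reagent therefore stayed free. That run still reads 8.2% single product at 15.0 min, and each single product counts for one reagent, so its uptake is at most 1.88, before any other mono adduct is counted; as an estimate, you take that ceiling as its uptake.

The flask has a ratio of 0.950. My reckoning goes along the ratio between those runs, which gives an uptake of 1.76. If the flask's reagent is counted as taken up, 54.0% of the substrate goes and 46.0% stays. Of what goes, 41.0% ends as bis adduct and 12.9% as the two mono adducts together.

The forecast says 47% substrate, 3% single product, 10% other mono adduct and 40% bis adduct, with more substrate and less bis adduct than my reckoning, and calls its split of the last two “inferred, not measured”.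

The flask gives 47.7% substrate, 2.72% single product, 9.84% other mono adduct and 39.7% bis adduct.

    substrate + reagent → other mono adduct (k = 7.80 M⁻¹ s⁻¹)
    reagent + single product → bis adduct (k = 4.80 M⁻¹ s⁻¹)
    substrate + reagent ⇌ single product (K = 2900 M⁻¹, k = 23.0 M⁻¹ s⁻¹)
    reagent + other mono adduct → bis adduct (k = 38.0 M⁻¹ s⁻¹)

At 20.0 min the flask still holds 3.1% of its reagent, so its uptake comes to 1.76, above the 1.68 read from the north run. A neighbour flask charged with 0.0019 M of reagent keeps 47% of that reagent and has 0.0358% substrate left, and its uptake comes to 2.00.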